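## Structural features

The target (C25H30O5) is a dihydrochalcone: two benzene rings joined by a C(=O)–CH2–CH2 chain, with no stereocentre and no stereodefined double bond, so every problem is one of regiochemistry and chemoselectivity. Ring A is a phloroglucinol nucleus fused to a 2,2-dimethyldihydropyran (a chroman: O1, C2 with two methyl groups, C3, C4). It carries hydroxyls at C5 and C7, the ketone at C6 between them and para to O1, and one hydrogen at C8. Ring B is a 4-hydroxyphenyl group with a 3-methylbut-2-enyl (prenyl) chain ortho to its hydroxyl. The fragile points are the ortho-prenylphenol of ring B (acid closes it to a second chroman, hydrogenation saturates it, electrophiles attack the alkene) and the electron-rich acylphloroglucinol ring (oxidation in base, acid-promoted opening and reclosure of the pyran that would exchange the 6-acyl and 8-acyl patterns). The real difficulty is to place the acyl group on C6 and not on C8 of a chroman-5,7-diol, two positions that electrophiles hardly distinguish, without exposing the prenyl group to Lewis acids. The key step uses the fact that C6 bears an acyl carbon while both neighbours, C5 and C7, bear oxygen: this ortho-acylphenol pattern is what results when the O–C(acyl) bond of a carboxylic acid adds across an aryne triple bond at C6–C7 (or C5–C6), with the second oxygen held as a triflate that steers the addition.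

## Logic of the disconnections

19 to 17 and 18. The aryl O–S bond of the ring A triflate and the O–C(acyl) bond of the ring B acetate are cut. Both masks are base-labile, so one hydroxide treatment removes them together, and since 17 and 18 differ only in which ring A oxygen carries the triflate, both converge on 19. The gain is that the ring B phenol stays hidden during the aryne step and that the isomer pair need be neither separated nor isolated: hydroxide is added to the flask in which the pair forms. The forward operation must attack sulfur and the acetyl carbon while leaving the ketone, the prenyl group and the pyran alone.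

17 and 18 to 10 and 14. The C6–C(=O) bond and the neighbouring aryl C7–O bond (C5–O for 18) are cut; both atoms come from the carboxyl group of 14. The ketone and one flanking oxygen are thus made at the point where the two halves meet, and the site of acylation is fixed by where silicon sits in 10, not by electrophilic substitution. The gain is two fragments of similar size, neither of which contains the sensitive acylphloroglucinol. The forward step needs oxygen to add distal and carbon proximal to the surviving triflate, the acyl shift to be faster than protonation of the aryl anion or loss of the second triflate, and the carboxylate to outcompete the prenyl alkene.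

10 to 8. The two aryl O–S bonds are cut, leaving the oxygens as secondary carbamates. These groups serve twice, as directors for the metalation and as latent phenols that fall off under mild base. The forward step must free two phenols next to a C–Si bond without acid or fluoride and triflate both, the one at C5 being hindered; it is therefore run in one flask through 9.

8 to 4. The C6–Si bond is cut. Silicon marks C6, the only ring position that lies between two carbamates. The gain is a silicon-free, easily made substrate. The forward step demands metalation at C6 and not at C8, in situ masking of both N–H bonds (5), and cold trapping of the aryllithium 6 to give 7.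

4 to 3. The two O–C(=O)N bonds are cut; this is a simple carbamoylation and places no special demand beyond complete double reaction.

3 to 1 and 2. The C4–C4a bond and the O1–C2 bond of the pyran are cut. Because 1 is threefold symmetric there is no regiochemical choice in this annulation. The forward step must stop after one annulation.

14 to 13, then to 11 and 12. The acetate O–C bond is cut first, then the aryl C–CH2 bond of the prenyl group ortho to the phenol. The gain is two cheap starting materials. The forward alkylation must go through carbon and not oxygen of the phenoxide, and the conditions after it must stay non-acidic so that the ortho-prenylphenol does not cyclise.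

## Other disconnections considered

Alternative 1: The cut is the C7–C8 bond of ring A, which is grown on a preformed dihydropyran. In the forward step LiN(SiMe3)2 would deprotonate the 6-methyl group of the acylmalonate A2 (dimethyl 2-[(2,2,6-trimethyl-3,4-dihydro-2H-pyran-5-yl)carbonyl]propanedioate); the vinylogous carbanion would attack one ester carbonyl, and loss of methanol with enolisation would give the chroman ester A1 (methyl 5,7-dihydroxy-2,2-dimethylchroman-6-carboxylate).
- In its favour: every ring A substituent is placed by construction, so the C6 versus C8 question never arises. On regiochemical certainty this plan is better than the chosen one, which relies on metalation at C6 over C8. It also uses no aryne, triflate or fluoride, and ordinary enolate chemistry scales well.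
- Against it here: the malonate C–H of A2 is far more acidic than the methyl group, so the ring closure has to proceed from a dianion onto an ester that belongs to a delocalised enolate and should be sluggish. A1 is still an ester; the ketone carbon–carbon bond to the ring B chain would have to be made afterwards at a carbonyl flanked by two hydrogen-bonded phenols, which calls for phenol protection and a multi-step ester-to-ketone conversion.
- Comparison: the chosen plan forms the ketone and its flanking oxygen in the fragment union itself and should be clearly shorter. Alternative 1 is the equal or the better on predictability of mechanism and on regiocontrol, and the weaker on step economy and convergence.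

Alternative 2: The cut is C4–C4a and O1–C2 of the pyran at the chromene oxidation level. Heating the para-O-(1,1-dimethylpropargyl) ether A3 would trigger an aromatic propargyl Claisen shift, tautomerisation, a 1,5-hydrogen shift and an oxa-6π electrocyclisation to give the 2H-chromene A4 (the 3,4-didehydro target).
- In its favour: the acyl group is attached while ring A is still symmetrical, and the para hydroxyl is the only ring A hydroxyl not hydrogen-bonded to the ketone, so it is alkylated selectively and the pyran oxygen ends para to the acyl group by design. Both ortho positions of that oxygen are equivalent, so one chromene should form. On regiocontrol this is better than the chosen plan, ring A needs no protecting groups, and the step count should be about equal.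
- Against it here: A4 has a C3=C4 double bond that must be hydrogenated in the presence of the prenyl alkene. A cis-disubstituted styrenic alkene against a trisubstituted one is a plausible but narrow selectivity (RhCl(PPh3)3 with H2, or diimide), and over-reduced material would be hard to remove. The acylphloroglucinol precursor would be made by Friedel–Crafts chemistry that threatens the prenyl group, and the ring B phenol may compete in the propargylation.
- Comparison: the chosen plan reaches the correct oxidation level directly and joins the halves late. Alternative 2 is the equal in simplicity of reagents and the better in regiochemical certainty, and the weaker in the chemoselectivity of its last step.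

Alternative 3: The cut is C3–C4 and O1–C2 of the pyran. Heating the Mannich base A5 would expel dimethylamine to give the ring A ortho-quinone methide A6, which would add isobutene in an inverse-demand hetero-Diels–Alder reaction (the alkene CH2 to the exocyclic methylene, oxygen to the tertiary carbon) to give the tris(methoxymethyl) ether A7 of the target.
- In its favour: like the chosen plan it forms two bonds in one step and delivers the saturated pyran directly, which is better than Alternative 2. The regiochemistry of the cycloaddition is unambiguous and isobutene is cheap.
- Against it here: isobutene is an unactivated gaseous alkene that needs pressure and a large excess. The quinone methide can instead be intercepted by the more electron-rich prenyl alkene of ring B or dimerise. Three methoxymethyl groups must be put on and then removed with acid, exactly the conditions that endanger the ortho-prenylphenol, whereas the chosen plan ends in base.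
- Comparison: Alternative 3 is the equal on bond economy of the key step and the weaker on protecting-group load, chemoselectivity toward the prenyl group and probable step count.

Key step: step 7

Remark on the chemistry: the target has no stereocentre and its only C=C bond carries two identical methyl groups, so no configuration has to be set. The structures of 10, 14 and 17 agree atom by atom with 19 (O1 para to the acyl carbon, oxygens at C5 and C7) and need no correction. The aryne insertion necessarily gives 17 together with its isomer 18; since hydroxide takes both to 19, neither is isolated and the cleavage is run in the flask of the aryne step.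

## Route

Step 1
Reactants: 1 phloroglucinol (threefold excess); 2 2-methylbut-3-en-2-ol
Product: 3 2,2-dimethylchroman-5,7-diol
Conditions: Amberlyst 15, THF, 65 °C
Reagents that add atoms: none
Why: Acid turns 2 into the 1,1-dimethylallyl cation, which alkylates the ring of 1 at carbon (Friedel–Crafts allylation), and the ortho-prenylphenol closes by Markovnikov hydroalkoxylation; the three positions of 1 are equivalent, so one mono-chroman forms, and the excess of 1 holds back a second annulation.

Step 2
Reactants: 3 2,2-dimethylchroman-5,7-diol
Product: 4 2,2-dimethylchroman-5,7-diyl bis(N-isopropylcarbamate)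
Conditions: iPrNCO (2.5 equiv), Et3N (cat.), CH2Cl2, rt
Reagents that add atoms: isopropyl isocyanate, CC(C)N=C=O
Why: Base-catalysed addition of both phenols to the isocyanate (carbamoylation) gives secondary carbamates, which direct metalation and, unlike N,N-dialkyl carbamates, can later be removed under mild base by an E1cB pathway.

Step 3
Reactants: 4 2,2-dimethylchroman-5,7-diyl bis(N-isopropylcarbamate)
Product: 8 2,2-dimethyl-6-(trimethylsilyl)chroman-5,7-diyl bis(N-isopropylcarbamate), via bis(N-TBS carbamate) 5 (not isolated), via 6-lithio bis(N-TBS carbamate) 6 (not isolated), via 6-trimethylsilyl bis(N-TBS carbamate) 7 (not isolated)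
Conditions: TBSOTf (2.2 equiv), TMEDA, Et2O, 0 °C to rt; n-BuLi (1.3 equiv), TMEDA, −78 °C; Me3SiCl, −78 °C to rt; aq NaHSO4
Reagents that add atoms: chlorotrimethylsilane, C[Si](C)(C)Cl
Why: N-silylation masks both N–H bonds, and directed ortho-metalation then removes the hydrogen at C6, the only site flanked by two carbamates (cooperative coordination, highest C–H acidity), whereas C8 has one carbamate and the weaker ring ether beside it. Me3SiCl traps the aryllithium cold and the N–Si bonds are hydrolysed on acidic work-up.

Step 4
Reactants: 8 2,2-dimethyl-6-(trimethylsilyl)chroman-5,7-diyl bis(N-isopropylcarbamate)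
Product: 10 2,2-dimethyl-6-(trimethylsilyl)chroman-5,7-diyl bis(trifluoromethanesulfonate), via 2,2-dimethyl-6-(trimethylsilyl)chroman-5,7-diol 9 (not isolated)
Conditions: DBU, Et2NH, MeCN, 40 °C; then PhNTf2 (3 equiv), rt
Reagents that add atoms: N-phenylbis(trifluoromethanesulfonimide), O=S(=O)(N(c1ccccc1)S(=O)(=O)C(F)(F)F)C(F)(F)F
Why: DBU deprotonates each carbamate N–H and the carbamate fragments (E1cB) to phenoxide and isopropyl isocyanate, which Et2NH scavenges as a urea; the phenoxides are triflated in the same flask, so the desilylation-prone silyl resorcinol is never isolated and neither acid nor fluoride touches the C–Si bond.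

Step 5
Reactants: 11 3-(4-hydroxyphenyl)propanoic acid; 12 prenyl bromide (1-bromo-3-methylbut-2-ene)
Product: 13 3-[4-hydroxy-3-(3-methylbut-2-enyl)phenyl]propanoic acid
Conditions: KOH (2.2 equiv), H2O, rt, vigorous stirring; then aq citric acid
Reagents that add atoms: none
Why: In water the phenoxide oxygen of the dianion is hydrogen-bonded, so the allylic bromide is attacked through the ortho carbon (C-alkylation of an ambident phenoxide, then rearomatisation) with the para position blocked; carboxylate alkylation is slow in water and any ester formed is saponified in the medium.

Step 6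
Reactants: 13 3-[4-hydroxy-3-(3-methylbut-2-enyl)phenyl]propanoic acid
Product: 14 3-[4-acetoxy-3-(3-methylbut-2-enyl)phenyl]propanoic acid
Conditions: Ac2O (1.5 equiv), aq NaOH, 0 °C; then aq citric acid to pH 3–4
Reagents that add atoms: acetic anhydride, CC(=O)OC(C)=O
Why: The phenoxide is acetylated by Ac2O under Schotten–Baumann conditions faster than the anhydride hydrolyses, and the carboxylic acid is recovered on mild acidification; the acetate keeps the ring B oxygen from adding to the aryne and is removed together with the triflate at the end of step 7.

Step 7
Reactants: 10 2,2-dimethyl-6-(trimethylsilyl)chroman-5,7-diyl bis(trifluoromethanesulfonate); 14 3-[4-acetoxy-3-(3-methylbut-2-enyl)phenyl]propanoic acid (1.5 equiv)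
Product: 19 1-(5,7-dihydroxy-2,2-dimethylchroman-6-yl)-3-[4-hydroxy-3-(3-methylbut-2-enyl)phenyl]propan-1-one, via 6,7-didehydro-2,2-dimethylchroman-5-yl triflate 15 (not isolated), via 5,6-didehydro-2,2-dimethylchroman-7-yl triflate 16 (not isolated), via 7-hydroxy 5-triflyloxy ketone acetate 17 (not isolated), via 5-hydroxy 7-triflyloxy ketone acetate 18 (not isolated)
Conditions: CsF (4 equiv), THF, 125 °C, sealed tube; cool to rt, then Et4NOH (aq, 8 equiv), 1,4-dioxane, rt to 40 °C, argon; aq citric acid
Reagents that add atoms: none
Why: Fluoride attacks silicon of 10 and either flanking triflate departs, giving the 3-triflyloxyarynes 15 (C6≡C7, triflate left on C5) and 16 (C5≡C6, triflate left on C7). The cesium carboxylate of 14 adds through oxygen to the aryne carbon remote from the surviving triflyloxy group (C7 of 15, C5 of 16), because that σ-withdrawing group distorts the triple bond and stabilises the negative charge that develops on the adjacent carbon, C6. The C6 aryl anion attacks the carbonyl of the aryl ester just formed through a four-membered transition state, and the strained alkoxide opens to the ortho-acylphenoxide, a net insertion of the aryne into the O–C(acyl) bond that forms C7–O (or C5–O) and C6–C(=O). The closest known reaction type is the insertion of arynes from ortho-silylaryl triflates into the C–O bond of carboxylic acids to give ortho-hydroxyaryl ketones, here run on a 3-triflyloxyaryne released from a 2-silyl-1,3-bis(triflate). No ring is closed and no stereocentre is formed. The regiochemistry needed, oxygen distal and carbon proximal to the remaining triflate, is secured by that triflate in both arynes, so 17 and 18 differ only in which oxygen is free and both carry the acyl group on C6. The acyl shift must also outrun protonation of the aryl anion and loss of the second triflate, which hot aprotic THF with no proton source other than the acid itself should favour, and the carboxylate must outcompete the prenyl alkene, which its far higher nucleophilicity should ensure. Because the two isomers need not be separated, Et4NOH is added to the cooled mixture: hydroxide attacks sulfur of the remaining aryl triflate (S–O cleavage, aryl oxygen kept) and the acetyl carbon of the ring B acetate (saponification), so 17 and 18 should converge on 19, the ketone, the prenyl group and the pyran being inert to base and the citric acid work-up too mild to cyclise the ortho-prenylphenol.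

## Compound list

1 | phloroglucinol (benzene-1,3,5-triol) | Oc1cc(O)cc(O)c1 | starting material
2 | 2-methylbut-3-en-2-ol | CC(C)(O)C=C | starting material
3 | 2,2-dimethylchroman-5,7-diol | CC1(C)CCc2c(O)cc(O)cc2O1 | intermediate
4 | 2,2-dimethylchroman-5,7-diyl bis(N-isopropylcarbamate) | CC(C)NC(=O)Oc1cc(OC(=O)NC(C)C)c2CCC(C)(C)Oc2c1 | intermediate
5 | 2,2-dimethylchroman-5,7-diyl bis[N-(tert-butyldimethylsilyl)-N-isopropylcarbamate] | CC(C)N([Si](C)(C)C(C)(C)C)C(=O)Oc1cc(OC(=O)N(C(C)C)[Si](C)(C)C(C)(C)C)c2CCC(C)(C)Oc2c1 | intermediate (not isolated)
6 | 6-lithio-2,2-dimethylchroman-5,7-diyl bis[N-(tert-butyldimethylsilyl)-N-isopropylcarbamate] | CC(C)N([Si](C)(C)C(C)(C)C)C(=O)Oc1cc2OC(C)(C)CCc2c(OC(=O)N(C(C)C)[Si](C)(C)C(C)(C)C)c1[Li] | intermediate (not isolated)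
7 | 2,2-dimethyl-6-(trimethylsilyl)chroman-5,7-diyl bis[N-(tert-butyldimethylsilyl)-N-isopropylcarbamate] | CC(C)N([Si](C)(C)C(C)(C)C)C(=O)Oc1cc2OC(C)(C)CCc2c(OC(=O)N(C(C)C)[Si](C)(C)C(C)(C)C)c1[Si](C)(C)C | intermediate (not isolated)
8 | 2,2-dimethyl-6-(trimethylsilyl)chroman-5,7-diyl bis(N-isopropylcarbamate) | CC(C)NC(=O)Oc1cc2OC(C)(C)CCc2c(OC(=O)NC(C)C)c1[Si](C)(C)C | intermediate
9 | 2,2-dimethyl-6-(trimethylsilyl)chroman-5,7-diol | CC1(C)CCc2c(O1)cc(O)c([Si](C)(C)C)c2O | intermediate (not isolated)
10 | 2,2-dimethyl-6-(trimethylsilyl)chroman-5,7-diyl bis(trifluoromethanesulfonate) | CC1(C)CCc2c(O1)cc(OS(=O)(=O)C(F)(F)F)c([Si](C)(C)C)c2OS(=O)(=O)C(F)(F)F | intermediate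
11 | 3-(4-hydroxyphenyl)propanoic acid | OC(=O)CCc1ccc(O)cc1 | starting material
12 | prenyl bromide (1-bromo-3-methylbut-2-ene) | CC(C)=CCBr | starting material
13 | 3-[4-hydroxy-3-(3-methylbut-2-enyl)phenyl]propanoic acid | CC(C)=CCc1cc(CCC(=O)O)ccc1O | intermediate
14 | 3-[4-acetoxy-3-(3-methylbut-2-enyl)phenyl]propanoic acid | CC(C)=CCc1cc(CCC(=O)O)ccc1OC(C)=O | intermediate
15 | 6,7-didehydro-2,2-dimethylchroman-5-yl trifluoromethanesulfonate (aryne) | CC1(C)CCC2=C(OS(=O)(=O)C(F)(F)F)C#CC=C2O1 | intermediate (not isolated)
16 | 5,6-didehydro-2,2-dimethylchroman-7-yl trifluoromethanesulfonate (aryne) | CC1(C)CCC2=C(O1)C=C(OS(=O)(=O)C(F)(F)F)C#C2 | intermediate (not isolated)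
17 | 6-{3-[4-acetoxy-3-(3-methylbut-2-enyl)phenyl]propanoyl}-7-hydroxy-2,2-dimethylchroman-5-yl trifluoromethanesulfonate | CC(C)=CCc1cc(CCC(=O)c2c(O)cc3c(c2OS(=O)(=O)C(F)(F)F)CCC(C)(C)O3)ccc1OC(C)=O | intermediate (not isolated)
18 | 6-{3-[4-acetoxy-3-(3-methylbut-2-enyl)phenyl]propanoyl}-5-hydroxy-2,2-dimethylchroman-7-yl trifluoromethanesulfonate | CC(C)=CCc1cc(CCC(=O)c2c(OS(=O)(=O)C(F)(F)F)cc3c(c2O)CCC(C)(C)O3)ccc1OC(C)=O | intermediate (not isolated)
19 | 1-(5,7-dihydroxy-2,2-dimethylchroman-6-yl)-3-[4-hydroxy-3-(3-methylbut-2-enyl)phenyl]propan-1-one | CC(C)=CCc1cc(CCC(=O)c2c(O)cc3c(c2O)CCC(C)(C)O3)ccc1O | target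

## Step count and least certain steps

Total step count: 7. Longest linear sequence: 5 steps (steps 1, 2, 3, 4, 7); the acid branch has 2 steps (5, 6) and joins at step 7.

Step 7 (key step).
- What may go wrong: protonation of the C6 aryl anion before the acyl shift, which ends in plain O-arylation of the acid; expulsion of the neighbouring triflate from that anion, which opens a second aryne and leads to multiple additions; an ene reaction of the aryne with the prenyl group; arylation of the product phenoxide by a second aryne; and, in the hydroxide stage, air oxidation of the electron-rich acylphloroglucinol phenoxide. The excess of 14, the hot aprotic medium and the argon atmosphere are meant to suppress these.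
- Fallback (from 4 and 13, returning at 19): 13 is condensed with MeNHOMe·HCl using EDC·HCl and iPr2NEt in CH2Cl2 to give the Weinreb amide 3-[4-hydroxy-3-(3-methylbut-2-enyl)phenyl]-N-methoxy-N-methylpropanamide F1. 4 is N-silylated and lithiated as in step 3 to 6, and the lithium phenoxide of F1 (LiN(SiMe3)2, THF) is added at −78 °C. Work-up with aq NaHSO4 collapses the chelated adduct and removes the N-silyl groups, giving the ketone 6-{3-[4-hydroxy-3-(3-methylbut-2-enyl)phenyl]propanoyl}-2,2-dimethylchroman-5,7-diyl bis(N-isopropylcarbamate) F2. DBU and Et2NH in MeCN at 40 °C then cleave both carbamates to give 19. This replaces the aryne by a Weinreb ketone synthesis on the same C6 carbanion.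

Step 3.
- What may go wrong: metalation at C8 (between the C7 carbamate and the ring oxygen) in competition with C6, which would carry through to an 8-acyl isomer; incomplete double N-silylation, which consumes base; carbamoyl migration to carbon (anionic Fries shift) if the aryllithium warms before trapping.
- Fallback (from 3, returning at 10): only O5 is given a directing group, whose single free ortho position is C6. 3 is monobenzylated (BnBr, K2CO3, acetone), the less hindered O7 being favoured on steric grounds alone; the wanted 7-(benzyloxy)-2,2-dimethylchroman-5-ol F3 is separated, and the other benzyl ethers are returned to 3 by hydrogenolysis. iPrNCO and Et3N give 7-(benzyloxy)-2,2-dimethylchroman-5-yl N-isopropylcarbamate F4. N-silylation, lithiation and Me3SiCl quench as in step 3 should give 7-(benzyloxy)-2,2-dimethyl-6-(trimethylsilyl)chroman-5-yl N-isopropylcarbamate F5, the carbamate dominating the weak ether directors. Hydrogenolysis (H2, Pd/C, EtOAc) gives 7-hydroxy-2,2-dimethyl-6-(trimethylsilyl)chroman-5-yl N-isopropylcarbamate F6, and DBU and Et2NH followed by PhNTf2, as in step 4, give 10.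

Step 5.
- What may go wrong: alkylation at the phenoxide oxygen, a second prenylation at the other ortho position, and hydrolysis of 12 in the aqueous base, all of which lower the return of 13.
- Fallback (from 11, returning at 13): the prenyl group is delivered by a sigmatropic shift. 11 is esterified (MeOH, cat. H2SO4) to methyl 3-(4-hydroxyphenyl)propanoate F7. 2 is converted with Boc2O into tert-butyl 2-methylbut-3-en-2-yl carbonate F8. Allylic etherification of F7 with F8 under Pd(PPh3)4, a zerovalent palladium catalyst (Tsuji–Trost type), gives the tertiary ether methyl 3-[4-(2-methylbut-3-en-2-yloxy)phenyl]propanoate F9. Heating in toluene brings about the aromatic Claisen rearrangement to methyl 3-[4-hydroxy-3-(3-methylbut-2-enyl)phenyl]propanoate F10, with the prenyl group necessarily ortho. LiOH in THF and water gives 13.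

Step 1.
- What may go wrong: a second annulation to a bis-chroman, arrest at the open-chain prenyl compound, or oligomerisation of the allyl cation.
- Fallback (from 1 and 12, returning at 3): C-alkylation and ring closure are separated. 1 is prenylated at carbon with 12 in aqueous KOH to give 2-(3-methylbut-2-enyl)benzene-1,3,5-triol F11, and a catalytic amount of p-toluenesulfonic acid in toluene then closes the pyran to 3.

## Further compounds

F1 | step 7 | 3-[4-hydroxy-3-(3-methylbut-2-enyl)phenyl]-N-methoxy-N-methylpropanamide | CC(C)=CCc1cc(CCC(=O)N(C)OC)ccc1O
F2 | step 7 | 6-{3-[4-hydroxy-3-(3-methylbut-2-enyl)phenyl]propanoyl}-2,2-dimethylchroman-5,7-diyl bis(N-isopropylcarbamate) | CC(C)=CCc1cc(CCC(=O)c2c(OC(=O)NC(C)C)cc3c(c2OC(=O)NC(C)C)CCC(C)(C)O3)ccc1O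
F3 | step 3 | 7-(benzyloxy)-2,2-dimethylchroman-5-ol | CC1(C)CCc2c(O)cc(OCc3ccccc3)cc2O1
F4 | step 3 | 7-(benzyloxy)-2,2-dimethylchroman-5-yl N-isopropylcarbamate | CC(C)NC(=O)Oc1cc(OCc2ccccc2)cc2OC(C)(C)CCc12
F5 | step 3 | 7-(benzyloxy)-2,2-dimethyl-6-(trimethylsilyl)chroman-5-yl N-isopropylcarbamate | CC(C)NC(=O)Oc1c([Si](C)(C)C)c(OCc2ccccc2)cc2OC(C)(C)CCc12
F6 | step 3 | 7-hydroxy-2,2-dimethyl-6-(trimethylsilyl)chroman-5-yl N-isopropylcarbamate | CC(C)NC(=O)Oc1c([Si](C)(C)C)c(O)cc2OC(C)(C)CCc12
F7 | step 5 | methyl 3-(4-hydroxyphenyl)propanoate | COC(=O)CCc1ccc(O)cc1
F8 | step 5 | tert-butyl 2-methylbut-3-en-2-yl carbonate | CC(C)(C)OC(=O)OC(C)(C)C=C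
F9 | step 5 | methyl 3-[4-(2-methylbut-3-en-2-yloxy)phenyl]propanoate | COC(=O)CCc1ccc(OC(C)(C)C=C)cc1
F10 | step 5 | methyl 3-[4-hydroxy-3-(3-methylbut-2-enyl)phenyl]propanoate | COC(=O)CCc1ccc(O)c(CC=C(C)C)c1
F11 | step 1 | 2-(3-methylbut-2-enyl)benzene-1,3,5-triol | CC(C)=CCc1c(O)cc(O)cc1O
A1 | alternative 1 | methyl 5,7-dihydroxy-2,2-dimethylchroman-6-carboxylate | COC(=O)c1c(O)cc2OC(C)(C)CCc2c1O
A2 | alternative 1 | dimethyl 2-[(2,2,6-trimethyl-3,4-dihydro-2H-pyran-5-yl)carbonyl]propanedioate | COC(=O)C(C(=O)OC)C(=O)C1=C(C)OC(C)(C)CC1
A3 | alternative 2 | 1-[2,6-dihydroxy-4-(2-methylbut-3-yn-2-yloxy)phenyl]-3-[4-hydroxy-3-(3-methylbut-2-enyl)phenyl]propan-1-one | CC(C)=CCc1cc(CCC(=O)c2c(O)cc(OC(C)(C)C#C)cc2O)ccc1O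
A4 | alternative 2 | 1-(5,7-dihydroxy-2,2-dimethyl-2H-chromen-6-yl)-3-[4-hydroxy-3-(3-methylbut-2-enyl)phenyl]propan-1-one | CC(C)=CCc1cc(CCC(=O)c2c(O)cc3c(c2O)C=CC(C)(C)O3)ccc1O
A5 | alternative 3 | 1-[3-(dimethylaminomethyl)-4-hydroxy-2,6-bis(methoxymethoxy)phenyl]-3-[4-(methoxymethoxy)-3-(3-methylbut-2-enyl)phenyl]propan-1-one | CC(C)=CCc1cc(CCC(=O)c2c(OCOC)cc(O)c(CN(C)C)c2OCOC)ccc1OCOC
A6 | alternative 3 | ring A ortho-quinone methide: 3,5-bis(methoxymethoxy)-4-{3-[4-(methoxymethoxy)-3-(3-methylbut-2-enyl)phenyl]propanoyl}-6-methylidenecyclohexa-2,4-dien-1-one | CC(C)=CCc1cc(CCC(=O)C2=C(OCOC)C(=C)C(=O)C=C2OCOC)ccc1OCOC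
A7 | alternative 3 | 1-[5,7-bis(methoxymethoxy)-2,2-dimethylchroman-6-yl]-3-[4-(methoxymethoxy)-3-(3-methylbut-2-enyl)phenyl]propan-1-one | CC(C)=CCc1cc(CCC(=O)c2c(OCOC)cc3c(c2OCOC)CCC(C)(C)O3)ccc1OCOC
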